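**Retrosynthetic overview**

1. Numbering (daucane): C1 = quaternary ring-fusion C–Me, C2–C3 = CH2CH2, C4 = C(OH)iPr, C5 = ring-fusion CH, C6 = CH–O-aroyl, C7 = CH2, C8 = C(OH)Me, C9=C10 = alkene; ring A = C1–C5, ring B = C1, C5–C10; β = face of the C1 methyl. The strategy rests on the cis C9=C10 alkene that sits directly on quaternary C1 inside the seven-membered ring, with C5/C6 across the C1–C5 bond: the footprint of a vinylcyclopropane (C1=C10, C9, C8, C7) that has taken up an alkyne (C5≡C6) tethered through C2–C3–C4.
2. Late disconnections: phenol TBS ether; C8–CH3 (methylcerium on the C8 enone); C8=O (allylic oxidation, C8 being the only allylic CH2); C6 ester; C6 carbinol (oxidation, then 4-OH-directed reduction, because the hydride-shift sequence leaves the C6 oxygen β).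
3. Stereorelay from C1: reagent-controlled reduction of C4=O, 4β-OH-directed β-epoxidation of C5=C6, stereospecific 1,2-hydride shift C4→C5 (5α-H, trans fusion, C4 ketone restored), then isopropylcerium addition to C4 from the α face.
4. Key disconnection: Rh(I)-catalysed asymmetric intramolecular [5+2] cycloaddition of the achiral ynone–vinylcyclopropane 11 forms C1–C5 and C6–C7; ring A and ring B are closed in the same step and C1 is set by the ligand.
5. Precursor 11 in five steps from cyclopropanecarboxaldehyde: Wittig, DIBAL-H, Appel, Weinreb-acetamide enolate alkylation, ethynyl Grignard.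

Key step: step 6

Remark on the chemistry: BINAP is used as the ligand enantiomer that gives (1R)-12; the first run settles the choice, and nothing else in the route changes either way.

**Route**

Step 1
Reactants: 1 cyclopropanecarboxaldehyde; 2 ethyl 2-(triphenylphosphoranylidene)propanoate
Product: 3 ethyl (E)-3-cyclopropyl-2-methylprop-2-enoate
Conditions: 2 (1.1 equiv), CH2Cl2, rt
Reagents that add atoms: none
Why: Wittig olefination with a stabilised α-branched ylide should give the trisubstituted (E)-enoate, the ester ending up trans to the cyclopropyl group.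

Step 2
Reactants: 3 ethyl (E)-3-cyclopropyl-2-methylprop-2-enoate
Product: 4 (E)-3-cyclopropyl-2-methylprop-2-en-1-ol
Conditions: DIBAL-H (2.2 equiv), CH2Cl2, −78 → 0 °C; Rochelle salt
Reagents that add atoms: none
Why: DIBAL-H 1,2-reduction of an α,β-unsaturated ester stops at the allylic alcohol and touches neither the alkene geometry nor the cyclopropane.

Step 3
Reactants: 4 (E)-3-cyclopropyl-2-methylprop-2-en-1-ol
Product: 5 (E)-(3-bromo-2-methylprop-1-en-1-yl)cyclopropane
Conditions: CBr4, PPh3, CH2Cl2, 0 °C
Reagents that add atoms: carbon tetrabromide, BrC(Br)(Br)Br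
Why: Appel bromination displaces the primary allylic oxyphosphonium by SN2 under neutral conditions, so allylic transposition and cyclopropylcarbinyl ring opening should not be triggered.

Step 4
Reactants: 5 (E)-(3-bromo-2-methylprop-1-en-1-yl)cyclopropane; 6 N-methoxy-N-methylacetamide
Product: 8 (E)-5-cyclopropyl-N-methoxy-N,4-dimethylpent-4-enamide, via lithium enolate of the acetamide 7 (not isolated)
Conditions: LDA (commercial solution), 6, THF, −78 °C; then 5, −78 → −40 °C
Reagents that add atoms: none
Why: Enolate alkylation (SN2) of the Weinreb acetamide with a primary allylic bromide, kept cold because the enolate is thermally labile, adds the two-carbon tether and leaves an acyl group fit for mono-addition.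

Step 5
Reactants: 8 (E)-5-cyclopropyl-N-methoxy-N,4-dimethylpent-4-enamide; 9 ethynylmagnesium bromide
Product: 11 (E)-7-cyclopropyl-6-methylhept-6-en-1-yn-3-one, via magnesium hemiaminal adduct 10 (not isolated)
Conditions: 9 (1.5 equiv), THF, 0 °C; inverse quench into cold 1 M HCl
Reagents that add atoms: none
Why: Weinreb ketone synthesis, in which the chelated adduct 10 survives until the acidic quench so that over-addition is avoided, and the inverse quench keeps the released amine protonated so that it cannot add to the terminal ynone.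

Step 6
Reactants: 11 (E)-7-cyclopropyl-6-methylhept-6-en-1-yn-3-one
Product: 12 (1R)-dienone [(R)-3a-methyl-3,3a,6,7-tetrahydroazulen-1(2H)-one; C4 ketone, C5=C6 and C9=C10 alkenes, angular methyl on C1]
Conditions: [Rh(BINAP)]SbF6 (10 mol%, enantiomer giving (1R)-12), DCE (0.02 M), 60 °C
Reagents that add atoms: none
Why: The cationic Rh(I) centre complexes the vinylcyclopropane and cleaves the C9–C7 cyclopropane bond oxidatively to an allyl–alkyl rhodium metallacycle, the ynone inserts at the allyl terminus C1 (bond C1–C5), and C6–C7 reductive elimination releases the cycloheptadiene. The closest known reaction is the intramolecular Rh-catalysed [5+2] cycloaddition of alkyne-tethered vinylcyclopropanes, including its enantioselective cationic Rh–bisphosphine and Rh–phosphoramidite forms. Ring A closes in the insertion step as a five-membered ring through the three-atom tether C2–C3–C4 (exo mode, fused and not bridged), and ring B closes by C(sp2)–C(sp3) reductive elimination from the eight-membered metallacycle, the former allyl unit delivering the cis C9=C10 alkene. The only new stereocentre, quaternary C1, is fixed when the chiral ligand selects the enantioface of the trisubstituted alkene for coordination and insertion (catalyst control on an achiral substrate). The step needs ring opening and intramolecular insertion to outrun oligomerisation of the terminal ynone, which high dilution, the short tether on the E alkene and the unhindered electron-poor alkyne should secure, and the unsubstituted cyclopropane leaves no regiochemical choice in the ring opening.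

Step 7
Reactants: 12 (1R)-dienone
Product: 13 (1R,4S)-dienol (12 with C4 reduced to the 4β-alcohol, OH cis to the C1 methyl)
Conditions: (R)-Me-CBS (20 mol%), catecholborane (1.5 equiv), toluene, −78 °C; MeOH, then aq. NaOH wash
Reagents that add atoms: none
Why: Corey–Bakshi–Shibata reduction, in which the (R)-oxazaborolidine, reading the fully substituted alkenyl carbon C5 as the large group and C3H2 as the small one, delivers hydride to the α face of C4 and sets the 4β (4S) carbinol by reagent control, while catecholborane at −78 °C spares both alkenes.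

Step 8
Reactants: 13 (1R,4S)-dienol
Product: 14 (1R,4S,5R,6R)-5β,6β-epoxy-4β-ol (epoxide oxygen and hydroxyl both on the face of the C1 methyl; C9=C10 retained)
Conditions: VO(acac)2 (5 mol%), tBuOOH (1.5 equiv, decane solution), CH2Cl2, 0 °C
Reagents that add atoms: tert-butyl hydroperoxide, CC(C)(C)OO
Why: Vanadium-catalysed hydroxyl-directed epoxidation delivers oxygen only to the allylic C5=C6 alkene and on the face of the 4β-hydroxyl, which sets C5 and C6 as the β-epoxide and leaves the isolated C9=C10 alkene alone.

Step 9
Reactants: 14 (1R,4S,5R,6R)-5β,6β-epoxy-4β-ol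
Product: 16 (1R,5S,6R)-6β-(triethylsilyloxy)-5αH C4 ketone (trans-fused, C9=C10 alkene), via epoxy triethylsilyl ether 15 (not isolated)
Conditions: TESOTf (2.5 equiv), iPr2NEt (3 equiv), 4 Å MS, CH2Cl2, −78 → −45 °C
Reagents that add atoms: triethylsilyl trifluoromethanesulfonate, CC[Si](CC)(CC)OS(=O)(=O)C(F)(F)F
Why: Silyl triflate-promoted semipinacol rearrangement of a 2,3-epoxy silyl ether by 1,2-hydride shift (the non-aldol aldol process), in which the C4–H bond, antiperiplanar to the breaking C5–O bond at the tertiary epoxide carbon, migrates to the α face of C5 with inversion, so that the trans ring fusion (5α-H) is set stereospecifically while C4 returns to the ketone and C6 keeps its β-oxygen as the TES ether.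

Step 10
Reactants: 16 (1R,5S,6R)-6β-(triethylsilyloxy)-5αH C4 ketone
Product: 18 (1R,4R,5S,6R)-4α-isopropyl-1β-methyl-5αH-bicyclic 9-ene-4β,6β-diol (overview numbering), via tertiary alcohol TES ether 17 (not isolated)
Conditions: iPrMgCl/CeCl3 (3 equiv each, premixed), THF, −78 °C; then 1 M HCl, THF/MeOH, 0 °C → rt
Reagents that add atoms: isopropylmagnesium chloride, CC(C)[Mg]Cl
Why: Organocerium 1,2-addition suppresses enolisation and β-elimination of the β-silyloxy ketone, and the isopropyl group should enter from the α face because the β face of C4 is screened by the axial C1 methyl and the 6β-OTES group, which sets 4β-OH/4α-iPr before the acidic work-up removes the TES ether.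

Step 11
Reactants: 18 (1R,4R,5S,6R)-4β,6β-diol
Product: 19 (1R,4R,5R)-4β-hydroxy-4α-isopropyl-1β-methyl-5αH-bicyclic 9-en-6-one
Conditions: Dess–Martin periodinane, NaHCO3, CH2Cl2, 0 °C
Reagents that add atoms: none
Why: Dess–Martin oxidation converts the only secondary alcohol into the C6 ketone under buffered non-basic conditions that leave the tertiary alcohol, the alkene and the epimerisable C5 centre untouched.

Step 12
Reactants: 19 (1R,4R,5R)-4β-hydroxy 6-ketone
Product: 20 (1R,4R,5S,6S)-4α-isopropyl-1β-methyl-5αH-bicyclic 9-ene-4β,6α-diol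
Conditions: Me4NBH(OAc)3 (5 equiv), MeCN/AcOH 1:1, −30 °C
Reagents that add atoms: none
Why: Evans–Saksena reduction, in which the acetoxyborohydride binds the tertiary 4β-hydroxyl (which lies on the β side of the C6 carbonyl plane) and delivers hydride intramolecularly to the β face of C6, giving the 1,3-anti diol with the equatorial 6α-alcohol against the steric preference of an external hydride.

Step 13
Reactants: 21 4-hydroxybenzoic acid
Product: 23 4-(tert-butyldimethylsilyloxy)benzoic acid, via bis-silylated acid 22 (not isolated)
Conditions: TBSCl (2.3 equiv), imidazole, DMF, rt; then AcOH/THF/H2O, rt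
Reagents that add atoms: tert-butyldimethylsilyl chloride, CC(C)(C)[Si](C)(C)Cl
Why: Silylation of both acidic OH groups followed by selective hydrolysis of the labile silyl ester leaves the phenol masked as its TBS ether and the carboxylic acid free.

Step 14
Reactants: 20 (1R,4R,5S,6S)-4β,6α-diol; 23 4-(tert-butyldimethylsilyloxy)benzoic acid
Product: 24 (1R,4R,5S,6S)-4β-hydroxy-4α-isopropyl-1β-methyl-5αH-bicyclic 9-en-6α-yl 4-(tert-butyldimethylsilyloxy)benzoate
Conditions: DCC, DMAP, CH2Cl2, rt
Reagents that add atoms: none
Why: Steglich esterification acylates the secondary equatorial 6α-hydroxyl while the hindered tertiary 4β-hydroxyl stays inert.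

Step 15
Reactants: 24 6α-aroyl ester
Product: 25 8-oxo derivative of 24 (C8 ketone conjugated with C9=C10)
Conditions: Rh2(cap)4 (1 mol%), tBuOOH (5 equiv), DCE, 40 °C
Reagents that add atoms: tert-butyl hydroperoxide, CC(C)(C)OO
Why: Dirhodium caprolactamate/TBHP allylic oxidation abstracts hydrogen from C8, the only carbon that carries allylic hydrogens, and the allyl radical should be oxygenated at C8 and not at C10, which is shielded by quaternary C1.

Step 16
Reactants: 25 C8 enone
Product: 26 (1R,4R,5S,6S,8R)-4β,8α-dihydroxy-8β-methyl compound, TBS ether of the target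
Conditions: MeLi/CeCl3 (3.5 equiv each, premixed), THF, −78 °C; AcOH quench at −78 °C
Reagents that add atoms: methyllithium, [Li]C
Why: Methylcerium 1,2-addition to the enone is fast at −78 °C while the hindered electron-rich aroyl ester reacts only slowly, and attack along the axial trajectory on the β face (antiperiplanar to the axial C7–H and away from the 6α-aroyloxy group) should place the methyl β and the hydroxyl α at C8.

Step 17
Reactants: 26 TBS ether of the target
Product: 27 (1R,4R,5S,6S,8R)-4β,8α-dihydroxy-5αH-dauc-9-en-6α-yl 4-hydroxybenzoate (CNP0280165.4)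
Conditions: TBAF/AcOH (1:1, 1.2 equiv), THF, 0 °C
Reagents that add atoms: none
Why: Buffered fluoride desilylation cleaves the aryl silyl ether selectively, without acyl migration or ionisation of the tertiary allylic alcohol.

**Compound list**

1 | cyclopropanecarboxaldehyde | O=CC1CC1 | starting material
2 | ethyl 2-(triphenylphosphoranylidene)propanoate | CCOC(=O)C(C)=P(c1ccccc1)(c1ccccc1)c1ccccc1 | starting material
3 | ethyl (E)-3-cyclopropyl-2-methylprop-2-enoate | CCOC(=O)/C(C)=C/C1CC1 | intermediate
4 | (E)-3-cyclopropyl-2-methylprop-2-en-1-ol | OC/C(C)=C/C1CC1 | intermediate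
5 | (E)-(3-bromo-2-methylprop-1-en-1-yl)cyclopropane | BrC/C(C)=C/C1CC1 | intermediate
6 | N-methoxy-N-methylacetamide | CC(=O)N(C)OC | starting material
7 | lithium enolate of N-methoxy-N-methylacetamide (not isolated) | [Li]OC(=C)N(C)OC | intermediate
8 | (E)-5-cyclopropyl-N-methoxy-N,4-dimethylpent-4-enamide | CON(C)C(=O)CC/C(C)=C/C1CC1 | intermediate
9 | ethynylmagnesium bromide | C#C[Mg]Br | starting material
10 | bromomagnesium alkoxide of the tetrahedral adduct of 8 and 9 (not isolated) | C#CC(O[Mg]Br)(CC/C(C)=C/C1CC1)N(C)OC | intermediate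
11 | (E)-7-cyclopropyl-6-methylhept-6-en-1-yn-3-one | C#CC(=O)CC/C(C)=C/C1CC1 | intermediate
12 | (1R)-dienone, (R)-3a-methyl-3,3a,6,7-tetrahydroazulen-1(2H)-one | O=C1CC[C@]2(C)C=CCCC=C21 | intermediate
13 | (1R,4S)-dienol, 4β-OH | O[C@H]1CC[C@]2(C)C=CCCC=C21 | intermediate
14 | (1R,4S,5R,6R)-5β,6β-epoxy-4β-ol | O[C@H]1CC[C@]2(C)C=CCC[C@H]3O[C@]321 | intermediate
15 | triethylsilyl ether of 14 (not isolated) | CC[Si](CC)(CC)O[C@H]1CC[C@]2(C)C=CCC[C@H]3O[C@]321 | intermediate
16 | (1R,5S,6R)-6β-(triethylsilyloxy)-5αH C4 ketone | O=C1CC[C@]2(C)C=CCC[C@@H](O[Si](CC)(CC)CC)[C@H]21 | intermediate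
17 | (1R,4R,5S,6R)-4β-hydroxy-4α-isopropyl-6β-(triethylsilyloxy) compound (not isolated) | CC(C)[C@]1(O)CC[C@]2(C)C=CCC[C@@H](O[Si](CC)(CC)CC)[C@H]21 | intermediate
18 | (1R,4R,5S,6R)-4β,6β-diol | CC(C)[C@]1(O)CC[C@]2(C)C=CCC[C@@H](O)[C@H]21 | intermediate
19 | (1R,4R,5R)-4β-hydroxy 6-ketone | CC(C)[C@]1(O)CC[C@]2(C)C=CCCC(=O)[C@H]21 | intermediate
20 | (1R,4R,5S,6S)-4β,6α-diol | CC(C)[C@]1(O)CC[C@]2(C)C=CCC[C@H](O)[C@H]21 | intermediate
21 | 4-hydroxybenzoic acid | OC(=O)c1ccc(O)cc1 | starting material
22 | tert-butyldimethylsilyl 4-(tert-butyldimethylsilyloxy)benzoate (not isolated) | CC(C)(C)[Si](C)(C)OC(=O)c1ccc(O[Si](C)(C)C(C)(C)C)cc1 | intermediate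
23 | 4-(tert-butyldimethylsilyloxy)benzoic acid | CC(C)(C)[Si](C)(C)Oc1ccc(C(=O)O)cc1 | intermediate
24 | (1R,4R,5S,6S)-4β-hydroxy 6α-[4-(tert-butyldimethylsilyloxy)benzoate] | CC(C)[C@]1(O)CC[C@]2(C)C=CCC[C@H](OC(=O)c3ccc(O[Si](C)(C)C(C)(C)C)cc3)[C@H]21 | intermediate
25 | (1R,4R,5S,6S)-8-oxo ester (C8 enone) | CC(C)[C@]1(O)CC[C@]2(C)C=CC(=O)C[C@H](OC(=O)c3ccc(O[Si](C)(C)C(C)(C)C)cc3)[C@H]21 | intermediate
26 | (1R,4R,5S,6S,8R)-TBS ether of the target | CC(C)[C@]1(O)CC[C@]2(C)C=C[C@](C)(O)C[C@H](OC(=O)c3ccc(O[Si](C)(C)C(C)(C)C)cc3)[C@H]21 | intermediate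
27 | (1R,4R,5S,6S,8R)-4β,8α-dihydroxy-5αH-dauc-9-en-6α-yl 4-hydroxybenzoate | CC(C)[C@]1(O)CC[C@]2(C)C=C[C@](C)(O)C[C@H](OC(=O)c3ccc(O)cc3)[C@H]21 | target

**Step count**

Total: 17 steps. Longest linear sequence: 16 steps (steps 1–12 and 14–17); step 13 is a one-step side branch.

**Steps most likely to fail**

Step 6. The ligand may discriminate poorly between the enantiofaces of the trisubstituted alkene that becomes quaternary C1, or cyclisation may be slow enough for oligomerisation of the terminal ynone to take over. Fallback: setting out from 11, the cycloaddition is run without a chiral ligand ([Rh(CO)2Cl]2, toluene, 80 °C) to give the racemic dienone F1. The (R)-CBS reduction of step 7 then turns the two enantiomers into diastereomeric allylic alcohols, 13 and the (1S,4S)-dienol F2, which are separated by chromatography. The route is rejoined at 13, so enantiopurity then comes from a reagent-controlled resolution and not from the cycloaddition.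

Step 9. The positive charge building at C5 may be discharged through other channels (1,2-shift of the vinyl or methyl group from C1, hydride shift from C6 to give the C6 ketone, or proton loss to an enol ether), so that the stereospecific C4→C5 hydride shift is not the main pathway. Fallback: setting out from 12, nucleophilic (Weitz–Scheffer) epoxidation (H2O2, NaOH, MeOH, 0 °C), expected to attack C6 axially on the α face, gives the 5α,6α-epoxy ketone F3. SmI2 (THF/MeOH, −90 °C) cleaves the C5–O bond to the 6α-hydroxy-5αH ketone F4, whose ring-fusion hydrogen now comes from enolate protonation, so a cis-fused isomer may have to be removed. Silylation (TESCl, imidazole) gives the 6α-triethylsilyloxy ketone F5, and iPrMgCl/CeCl3 followed by acidic work-up passes through the tertiary alcohol TES ether F6 to the diol. The route is rejoined at 20, and steps 11 and 12 are then not needed.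

Step 16. Facial selectivity at C8 may be poor, because the angular C1 methyl lies across the ring on the face that must be attacked, or the ester may be attacked in part. Fallback: setting out from 25, Wittig methylenation (Ph3P=CH2, THF, 0 °C) gives the 8-methylene diene F7. Epoxidation of the exocyclic alkene (dimethyldioxirane, acetone, −20 °C) gives the spiro-epoxide F8: an electrophilic oxygen takes the face that a nucleophile prefers, so if methylcerium favours the α face the oxygen will too, which is the configuration needed. Iodide opening at the CH2 terminus (LiI, AcOH, THF, 0 °C) gives the iodohydrin F9, and radical deiodination (Bu3SnH, AIBN, toluene, 80 °C), which the ester tolerates, converts CH2I into the methyl group. The route is rejoined at 26.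

**Further compounds**

F1 | step 6 | racemic dienone (rac-12) | O=C1CCC2(C)C=CCCC=C21
F2 | step 6 | (1S,4S)-dienol, diastereomer of 13 | O[C@H]1CC[C@@]2(C)C=CCCC=C21
F3 | step 9 | (1R)-5α,6α-epoxy C4 ketone | O=C1CC[C@]2(C)C=CCC[C@@H]3O[C@@]321
F4 | step 9 | (1R,5S,6S)-6α-hydroxy-5αH C4 ketone | O=C1CC[C@]2(C)C=CCC[C@H](O)[C@H]21
F5 | step 9 | (1R,5S,6S)-6α-(triethylsilyloxy)-5αH C4 ketone | O=C1CC[C@]2(C)C=CCC[C@H](O[Si](CC)(CC)CC)[C@H]21
F6 | step 9 | (1R,4R,5S,6S)-4β-hydroxy-4α-isopropyl-6α-(triethylsilyloxy) compound | CC(C)[C@]1(O)CC[C@]2(C)C=CCC[C@H](O[Si](CC)(CC)CC)[C@H]21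
F7 | step 16 | 8-methylene diene ester | CC(C)[C@]1(O)CC[C@]2(C)C=CC(=C)C[C@H](OC(=O)c3ccc(O[Si](C)(C)C(C)(C)C)cc3)[C@H]21
F8 | step 16 | C8 spiro-epoxide, oxygen α | CC(C)[C@]1(O)CC[C@]2(C)C=C[C@@]3(CO3)C[C@H](OC(=O)c4ccc(O[Si](C)(C)C(C)(C)C)cc4)[C@H]21
F9 | step 16 | 8α-hydroxy-8β-(iodomethyl) ester | CC(C)[C@]1(O)CC[C@]2(C)C=C[C@](CI)(O)C[C@H](OC(=O)c3ccc(O[Si](C)(C)C(C)(C)C)cc3)[C@H]21
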